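**Strategy.** The target is read as a Cope product: its ring A alkene (C2=C3) and the enol form of the C8 ketone toward C7 flank the C1–C8a bond as a 1,5-diene. The key step is therefore a thermal [3,3] shift of bicyclo[2.2.2]octene silyl enol ether 15, which forms C1–C8a, closes ring A with a cis ring fusion and breaks a sacrificial bond between the fully substituted carbons C3 and C7. The cage, built by a silicon-tethered Diels–Alder reaction of an organocatalytically made dienol with a butenolide lactol, fixes the endo ester and (E)-acrylate that the boat transition state turns into the C1/C4 trans diester.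

Key step: step 8

Remark: the target is numbered as a hexahydronaphthalene (C1 and C4 carry the ring A esters, C3 and C6 the hexadecyl groups, C7 the ring B ester, C8 the ketone, C4a/C8a the ring fusion); lactol 8 is used as the racemate because its acetal carbon is labile and disappears in step 6.

Step 1
Reactants: 1 octadec-1-ene; 2 (E)-but-2-enal
Product: 3 (E)-nonadec-2-enal
Conditions: second-generation Hoveyda–Grubbs catalyst (2 mol %), 2 (5 equiv), CH2Cl2, 40 °C
Reagents that add atoms: none
Why: Olefin cross-metathesis of a terminal alkene with an enal partner should give the E-enal under thermodynamic control, propene being lost.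

Step 2
Reactants: 3 (E)-nonadec-2-enal; 4 methyl 3-oxobutanoate
Product: 5 methyl (1S,6R)-6-hexadecyl-2-oxocyclohex-3-ene-1-carboxylate
Conditions: (S)-α,α-diphenylprolinol trimethylsilyl ether (10 mol %), PhCO2H (10 mol %), PhMe, rt; then p-TsOH·H2O (20 mol %), 40 °C
Reagents that add atoms: none
Why: Iminium-catalysed Michael addition of the β-keto ester to the enal, on the face anti to the diphenyl(silyloxy)methyl group, is expected to set C6 as R, and acid-promoted intramolecular aldol condensation of the methyl ketone onto the aldehyde closes the cyclohexenone (organocatalytic Michael/aldol condensation), C1 settling trans to the hexadecyl group.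

Step 3
Reactants: 6 octadecanal; 7 glyoxylic acid monohydrate
Product: 8 4-hexadecyl-5-hydroxyfuran-2(5H)-one (racemic)
Conditions: morpholine hydrochloride (1.0 equiv), 1,4-dioxane/H2O, reflux
Reagents that add atoms: none
Why: Amine-mediated aldol condensation of the aldehyde α-carbon with glyoxylic acid gives the (Z)-3-formylacrylic acid, which closes to the γ-hydroxybutenolide with the hexadecyl group on the β-carbon.

Step 4
Reactants: 5 methyl (1S,6R)-6-hexadecyl-2-oxocyclohex-3-ene-1-carboxylate; 8 4-hexadecyl-5-hydroxyfuran-2(5H)-one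
Product: 10 methyl (6R)-6-hexadecyl-2-({[(3-hexadecyl-5-oxo-2,5-dihydrofuran-2-yl)oxy]di(propan-2-yl)silyl}oxy)cyclohexa-1,3-diene-1-carboxylate (both epimers at the acetal carbon), via chlorosilyl dienol ether 9 (not isolated)
Conditions: iPr2SiCl2 (3 equiv), Et3N, CH2Cl2, 0 °C to rt; excess silane removed in vacuo; then 8, imidazole, CH2Cl2, rt; used crude
Reagents that add atoms: dichlorodi(propan-2-yl)silane CC(C)[Si](Cl)(Cl)C(C)C
Why: O-silylation of the hydrogen-bonded enol of the β-keto ester and then of the lactol hydroxyl should give the unsymmetrical silyl ketal (temporary silicon connection), in which no stereocenter of the target is set and the acetal carbon is present as both epimers.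

Step 5
Reactants: 10 silyl ketal triene
Product: 12 keto lactol (bicyclo[2.2.2]octan-2-one; C1 CO2Me; hexadecyl on C6 and C7; cis-fused γ-hydroxy-γ-lactone with its carbonyl on C5 and its lactol carbon on C6, both syn to the C2 bridge), via silicon-bridged cycloadduct 11 (not isolated)
Conditions: iPr2NEt (0.3 equiv), BHT, PhMe (0.01 M), 160 °C, sealed tube; then HF·pyridine, THF, 0 °C
Reagents that add atoms: none
Why: In this type 2 intramolecular Diels–Alder reaction the four-atom O–Si–O–C tether joins C1 of the diene to the hexadecyl-bearing β-carbon of the butenolide and holds the lactone endo, the dienophile adds anti to the pseudoaxial C6 hexadecyl group (which fixes the bridgeheads and thereby C4a and C4 of the target), the acetal epimers of 10 are expected to interconvert by amine-mediated γ-deprotonation of the butenolide so that both drain through the one epimer that can reach this transition state, and HF then cleaves both Si–O bonds.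

Step 6
Reactants: 12 keto lactol
Product: 14 dimethyl (1S,4R,5S,6S,7R)-6,7-dihexadecyl-6-[(E)-3-methoxy-3-oxoprop-1-en-1-yl]-2-oxobicyclo[2.2.2]octane-1,5-dicarboxylate, via carboxylic acid 13 (not isolated)
Conditions: Ph3P=CHCO2Me (2 equiv), PhMe, 100 °C; then MeOH, Me3SiCHN2, 0 °C
Reagents that add atoms: methyl (triphenylphosphoranylidene)acetate COC(=O)C=P(c1ccccc1)(c1ccccc1)c1ccccc1; (trimethylsilyl)diazomethane C[Si](C)(C)C=[N+]=[N-]
Why: The lactol is in equilibrium with its aldehyde acid, which the stabilised ylide should trap as the E-acrylate (Wittig reaction), and the freed acid is methylated without base so that C5 is not epimerised.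

Step 7
Reactants: 14 bicyclic keto triester
Product: 15 dimethyl (1S,4R,5S,6S,7R)-2-{[tert-butyl(dimethyl)silyl]oxy}-6,7-dihexadecyl-6-[(E)-3-methoxy-3-oxoprop-1-en-1-yl]bicyclo[2.2.2]oct-2-ene-1,5-dicarboxylate (acrylate and C5 ester syn to the C2=C3 bridge)
Conditions: TBSOTf (1.5 equiv), Et3N (3 equiv), CH2Cl2, 0 °C to rt
Reagents that add atoms: tert-butyldimethylsilyl trifluoromethanesulfonate CC(C)(C)[Si](C)(C)OS(=O)(=O)C(F)(F)F
Why: Soft enolisation with a silyl triflate and an amine can give only the enol ether toward C3, because C1 is a quaternary bridgehead, and no stereocenter changes.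

Step 8
Reactants: 15 bicyclic silyl enol ether
Product: 16 trimethyl (1R,4S,4aR,6R,8aS)-8-{[tert-butyl(dimethyl)silyl]oxy}-3,6-dihexadecyl-1,4,4a,5,6,8a-hexahydronaphthalene-1,4,7-tricarboxylate
Conditions: PhMe (degassed), 130 °C, sealed tube
Reagents that add atoms: none
Why: Thermal [3,3]-sigmatropic (Cope) rearrangement of the 1,5-diene made of the acrylate C=C, the C6–C1 bond and the silyl enol ether C2=C3 of 15: the acrylate α-carbon bonds to C3 (C1–C8a of the target) while the bond between the fully substituted C6 and C1 (C3–C7 of the target) breaks. The closest known reaction type is the Cope rearrangement of endo-5-vinylbicyclo[2.2.2]oct-2-enes to cis-fused hexalins, the neutral counterpart of the anionic oxy-Cope route to cis-decalins. Ring A is closed suprafacially on both allyl halves through the boat-shaped six-centre array that the cage enforces, in effect a 6-endo closure of the acrylate α-carbon onto C3. The new stereocenter C8a is set by the cage, since the vinyl group can reach C3 only from the face carrying the C5–C6 bridge (cis fusion), and the new stereocenter C1 is set by the E geometry of the acrylate, whose ester points outward in the boat and ends cis to C8; C4 and C4a are carried over, so the endo ester ends trans to C5. The step needs the [3,3] path to beat cycloreversion, 1,3-shift and loss of the silyl group, which the endo vinyl group held over the enol ether, the weak, doubly allylic, ester-flanked C6–C1 bond and the gain of push–pull conjugation in the β-silyloxy acrylate should secure.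

Step 9
Reactants: 16 hexalin silyl enol ether
Product: 18 trimethyl (1R,4S,4aR,8aS)-3,6-dihexadecyl-8-oxo-1,4,4a,5,8,8a-hexahydronaphthalene-1,4,7-tricarboxylate, via C7 phenylselenide 17 (not isolated)
Conditions: Bu4NF (1.0 equiv), THF, −78 °C; PhSeCl (1.05 equiv), −78 °C; then 30% aq H2O2, pyridine, CH2Cl2, 0 °C to rt
Reagents that add atoms: none
Why: Fluoride releases the β-keto ester enolate, which should be selenenylated at C7 anti to the neighbouring hexadecyl group, and oxidation to the selenoxide with syn elimination toward the only β-hydrogen (on C6, cis to selenium) gives the enone and erases the C6 stereocenter that steered the cycloaddition.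

**Compound list**

1 | octadec-1-ene | C=CCCCCCCCCCCCCCCCC | starting material
2 | (E)-but-2-enal | C/C=C/C=O | starting material
3 | (E)-nonadec-2-enal | CCCCCCCCCCCCCCCC/C=C/C=O | intermediate
4 | methyl 3-oxobutanoate | COC(=O)CC(C)=O | starting material
5 | methyl (1S,6R)-6-hexadecyl-2-oxocyclohex-3-ene-1-carboxylate | COC(=O)[C@@H]1C(=O)C=CC[C@H]1CCCCCCCCCCCCCCCC | intermediate
6 | octadecanal | CCCCCCCCCCCCCCCCCC=O | starting material
7 | glyoxylic acid monohydrate | OC(O)C(=O)O | starting material
8 | 4-hexadecyl-5-hydroxyfuran-2(5H)-one (racemic) | O=C1C=C(CCCCCCCCCCCCCCCC)C(O)O1 | intermediate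
9 | methyl (6R)-2-{[chloro-di(propan-2-yl)silyl]oxy}-6-hexadecylcyclohexa-1,3-diene-1-carboxylate | COC(=O)C1=C(O[Si](Cl)(C(C)C)C(C)C)C=CC[C@H]1CCCCCCCCCCCCCCCC | intermediate (not isolated)
10 | methyl (6R)-6-hexadecyl-2-({[(3-hexadecyl-5-oxo-2,5-dihydrofuran-2-yl)oxy]di(propan-2-yl)silyl}oxy)cyclohexa-1,3-diene-1-carboxylate, both acetal epimers | COC(=O)C1=C(O[Si](C(C)C)(C(C)C)OC2OC(=O)C=C2CCCCCCCCCCCCCCCC)C=CC[C@H]1CCCCCCCCCCCCCCCC | intermediate
11 | silicon-bridged cycloadduct (bicyclo[2.2.2]oct-2-ene; C2 enol oxygen and C6 acetal oxygen joined through Si(iPr)2; γ-lactone across C5/C6 syn to C2=C3) | COC(=O)[C@]12[C@H](CCCCCCCCCCCCCCCC)C[C@@H]3C=C1O[Si](C(C)C)(C(C)C)O[C@H]4OC(=O)[C@@H]3[C@@]24CCCCCCCCCCCCCCCC | intermediate (not isolated)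
12 | keto lactol (methyl 6,7-dihexadecyl-2-oxobicyclo[2.2.2]octane-1-carboxylate with a cis-fused γ-hydroxy-γ-lactone across C5 and C6, syn to the C2 bridge; lactol carbon as both epimers) | COC(=O)[C@]12[C@H](CCCCCCCCCCCCCCCC)C[C@H](CC1=O)[C@@H]3C(=O)OC(O)[C@]23CCCCCCCCCCCCCCCC | intermediate
13 | (1S,4R,5S,6S,7R)-6,7-dihexadecyl-1-(methoxycarbonyl)-6-[(E)-3-methoxy-3-oxoprop-1-en-1-yl]-2-oxobicyclo[2.2.2]octane-5-carboxylic acid | COC(=O)[C@]12[C@H](CCCCCCCCCCCCCCCC)C[C@H](CC1=O)[C@H](C(=O)O)[C@@]2(/C=C/C(=O)OC)CCCCCCCCCCCCCCCC | intermediate (not isolated)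
14 | dimethyl (1S,4R,5S,6S,7R)-6,7-dihexadecyl-6-[(E)-3-methoxy-3-oxoprop-1-en-1-yl]-2-oxobicyclo[2.2.2]octane-1,5-dicarboxylate | COC(=O)[C@]12[C@H](CCCCCCCCCCCCCCCC)C[C@H](CC1=O)[C@H](C(=O)OC)[C@@]2(/C=C/C(=O)OC)CCCCCCCCCCCCCCCC | intermediate
15 | dimethyl (1S,4R,5S,6S,7R)-2-{[tert-butyl(dimethyl)silyl]oxy}-6,7-dihexadecyl-6-[(E)-3-methoxy-3-oxoprop-1-en-1-yl]bicyclo[2.2.2]oct-2-ene-1,5-dicarboxylate | COC(=O)[C@]12[C@H](CCCCCCCCCCCCCCCC)C[C@H](C=C1O[Si](C)(C)C(C)(C)C)[C@H](C(=O)OC)[C@@]2(/C=C/C(=O)OC)CCCCCCCCCCCCCCCC | intermediate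
16 | trimethyl (1R,4S,4aR,6R,8aS)-8-{[tert-butyl(dimethyl)silyl]oxy}-3,6-dihexadecyl-1,4,4a,5,6,8a-hexahydronaphthalene-1,4,7-tricarboxylate | CCCCCCCCCCCCCCCCC1=C[C@@H](C(=O)OC)[C@H]2C(O[Si](C)(C)C(C)(C)C)=C(C(=O)OC)[C@H](CCCCCCCCCCCCCCCC)C[C@H]2[C@@H]1C(=O)OC | intermediate
17 | trimethyl (1R,4S,4aR,6R,7S,8aS)-3,6-dihexadecyl-8-oxo-7-(phenylselanyl)-1,4,4a,5,6,7,8,8a-octahydronaphthalene-1,4,7-tricarboxylate (selenium trans to the C6 hexadecyl group) | CCCCCCCCCCCCCCCCC1=C[C@@H](C(=O)OC)[C@H]2C(=O)[C@@](C(=O)OC)([Se]c3ccccc3)[C@H](CCCCCCCCCCCCCCCC)C[C@H]2[C@@H]1C(=O)OC | intermediate (not isolated)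
18 | trimethyl (1R,4S,4aR,8aS)-3,6-dihexadecyl-8-oxo-1,4,4a,5,8,8a-hexahydronaphthalene-1,4,7-tricarboxylate | CCCCCCCCCCCCCCCCC1=C[C@@H](C(=O)OC)[C@H]2C(=O)C(C(=O)OC)=C(CCCCCCCCCCCCCCCC)C[C@H]2[C@@H]1C(=O)OC | target

**Step count.** Total: 9 steps. Longest linear sequence: 8 steps (1, 2, 4, 5, 6, 7, 8, 9); step 3 is the side branch.

**Steps most likely to fail**

Step 5. The cycloaddition joins two fully substituted carbons. Ring closure may therefore be slower than cleavage of the silyl ketal or oxidation of the dienol ether to the arene, and the acetal epimer that cannot reach the transition state may fail to epimerise. The fallback sets out from 8 and 9 and comes back at 14; it replaces the dienophile with a doubly activated maleate that has no acetal stereocenter. Oxidation of 8 (MnO2, CH2Cl2) should give 3-hexadecylfuran-2,5-dione F1. Methanolysis, mainly at the less hindered carbonyl, gives (2Z)-2-hexadecyl-4-methoxy-4-oxobut-2-enoic acid F2. F2, imidazole and chlorosilane 9 give the silyl ester triene F3. Heating closes the same seven-membered tether ring to the bridged cycloadduct F4, which HF·pyridine opens to the keto acid F5. Oxalyl chloride gives the acid chloride F6, Bu3SnH with Pd(PPh3)4 reduces it to the aldehyde F7, and the Wittig reaction of step 6 on F7 gives 14.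

Step 8. The [3,3] shift may need a temperature at which the silyl enol ether is lost or the cage opens by cycloreversion or a 1,3-shift before ring A closes. The fallback sets out from 14 and comes back at 17; it uses charge acceleration in place of heat. The potassium enolate of 14 (KN(SiMe3)2, 18-crown-6, THF, −78 to 0 °C) should undergo the same [3,3] shift at low temperature, driven by the change from a ketone enolate to a β-keto ester enolate. Protonation gives the β-keto ester trimethyl (1R,4S,4aR,6R,8aS)-3,6-dihexadecyl-8-oxo-1,4,4a,5,6,7,8,8a-octahydronaphthalene-1,4,7-tricarboxylate F8, and NaH followed by PhSeCl converts F8 into 17.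

Step 9. Selenium may be delivered to the face of C7 cis to the hexadecyl group, which leaves no syn hydrogen for the elimination, and the peroxide may attack the ring A alkene. The fallback sets out from 16 and comes back at 18 with no new compound (F0). Saegusa–Ito oxidation with Pd(OAc)2 (1.2 equiv, MeCN, 40 °C) goes through a palladium enolate that can reach either face before β-hydride elimination and needs no peroxide.

**Further compounds**

F1 | step 5 | 3-hexadecylfuran-2,5-dione | O=C1OC(=O)C(CCCCCCCCCCCCCCCC)=C1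
F2 | step 5 | (2Z)-2-hexadecyl-4-methoxy-4-oxobut-2-enoic acid | COC(=O)/C=C(/CCCCCCCCCCCCCCCC)C(=O)O
F3 | step 5 | silyl ester triene from 9 and F2 | COC(=O)C1=C(O[Si](C(C)C)(C(C)C)OC(=O)C(\CCCCCCCCCCCCCCCC)=C/C(=O)OC)C=CC[C@H]1CCCCCCCCCCCCCCCC
F4 | step 5 | silyl ester bridged cycloadduct | COC(=O)[C@]12[C@H](CCCCCCCCCCCCCCCC)C[C@@H]3C=C1O[Si](C(C)C)(C(C)C)OC(=O)[C@@]2(CCCCCCCCCCCCCCCC)[C@H]3C(=O)OC
F5 | step 5 | 6,7-dihexadecyl-1,5-bis(methoxycarbonyl)-2-oxobicyclo[2.2.2]octane-6-carboxylic acid | COC(=O)[C@]12[C@H](CCCCCCCCCCCCCCCC)C[C@H](CC1=O)[C@H](C(=O)OC)[C@@]2(C(=O)O)CCCCCCCCCCCCCCCC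
F6 | step 5 | acid chloride of F5 | COC(=O)[C@]12[C@H](CCCCCCCCCCCCCCCC)C[C@H](CC1=O)[C@H](C(=O)OC)[C@@]2(C(=O)Cl)CCCCCCCCCCCCCCCC
F7 | step 5 | dimethyl 6-formyl-6,7-dihexadecyl-2-oxobicyclo[2.2.2]octane-1,5-dicarboxylate | COC(=O)[C@]12[C@H](CCCCCCCCCCCCCCCC)C[C@H](CC1=O)[C@H](C(=O)OC)[C@@]2(C=O)CCCCCCCCCCCCCCCC
F8 | step 8 | trimethyl (1R,4S,4aR,6R,8aS)-3,6-dihexadecyl-8-oxo-1,4,4a,5,6,7,8,8a-octahydronaphthalene-1,4,7-tricarboxylate | CCCCCCCCCCCCCCCCC1=C[C@@H](C(=O)OC)[C@H]2C(=O)C(C(=O)OC)[C@H](CCCCCCCCCCCCCCCC)C[C@H]2[C@@H]1C(=O)OC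
F0 | step 9 | none | none
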